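**Plan**

- Sikokianin A is a (2S,3S,2''S,3''S)-3,3''-biflavanone. In each pyranone ring C, C3 carries its hydrogen on the face opposite the C2 aryl group and C4 carries oxygen, which is the pattern left by syn hydroboration–oxidation of a C3=C4 bond from the face away from the C2 aryl group.
- Retrosynthesis: both C4 ketones go back to carbinols; then C3–H/C4–O and C3''–H/C4''–O are cut together, leaving a penta-O-benzyl 3,3''-bi(2-aryl-2H-chromene).
- The C3–C3'' bond is cut next (alkenyl bromide plus alkenyl boronate); each bromide comes from a 2-aryl-2H-chromene-3-carbaldehyde by loss of the formyl carbon.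
- Each chromene is cut at O1–C2 and C3–C4 into one common salicylaldehyde and a cinnamaldehyde.
- Forward: the two pyran rings are made separately, joined at C3–C3'', functionalised at C3/C4 and C3''/C4'' in one operation, oxidised and debenzylated.
- Stereochemistry: C2 and C2'' come from a prolinol silyl ether catalyst; C3 and C3'' come from borane adding anti to each C2 aryl group; the C4 carbinol centres are transient.

Key step: step 11

Remark: flavonoid locants are used (O1, C2, C3, C4, C4a to C8a; ring A is the benzo ring, ring C the pyran ring; double primes mark the unit bearing the 4-hydroxyphenyl group).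

Assumption: the sense of induction in steps 3 and 4 is taken from the usual shielding model of the E-iminium ion, not from a remembered assignment. If the configuration found were the opposite, the (R)-catalyst would be used with no other change. (E)-4-(Benzyloxy)cinnamaldehyde is made in step 2 rather than bought.

**Route**

Step 1
Reactants: 1 2,4,6-trihydroxybenzaldehyde; 2 benzyl bromide
Product: 3 2,4-bis(benzyloxy)-6-hydroxybenzaldehyde
Conditions: K2CO3 (2.1 equiv), 2 (2.05 equiv), DMF, 0 °C to rt
Reagents that add atoms: none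
Why: Williamson etherification, in which the para hydroxyl and one ortho hydroxyl are alkylated while the last ortho hydroxyl, hydrogen-bonded to the formyl group, should stay free with two equivalents of bromide.

Step 2
Reactants: 4 4-(benzyloxy)benzaldehyde; 5 (triphenylphosphoranylidene)acetaldehyde
Product: 6 (E)-3-[4-(benzyloxy)phenyl]prop-2-enal
Conditions: toluene, 80 °C
Reagents that add atoms: none
Why: Wittig olefination with a formyl-stabilised ylide, which should give the E-enal.

Step 3
Reactants: 3 2,4-bis(benzyloxy)-6-hydroxybenzaldehyde; 7 (E)-4-methoxycinnamaldehyde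
Product: 8 (R)-5,7-bis(benzyloxy)-2-(4-methoxyphenyl)-2H-chromene-3-carbaldehyde
Conditions: (S)-2-[diphenyl(trimethylsilyloxy)methyl]pyrrolidine (20 mol %), 2-nitrobenzoic acid (20 mol %), 4 Å molecular sieves, toluene, rt
Reagents that add atoms: none
Why: Organocatalytic domino oxa-Michael/aldol condensation, in which the phenol adds to the β-carbon of the E-iminium ion on the face not covered by the diphenyl(silyloxy)methyl group, the enamine closes onto the formyl group and water is lost, so that C2 should be set as R.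

Step 4
Reactants: 3 2,4-bis(benzyloxy)-6-hydroxybenzaldehyde; 6 (E)-3-[4-(benzyloxy)phenyl]prop-2-enal
Product: 9 (R)-5,7-bis(benzyloxy)-2-[4-(benzyloxy)phenyl]-2H-chromene-3-carbaldehyde
Conditions: (S)-2-[diphenyl(trimethylsilyloxy)methyl]pyrrolidine (20 mol %), 2-nitrobenzoic acid (20 mol %), 4 Å molecular sieves, toluene, rt
Reagents that add atoms: none
Why: The same domino oxa-Michael/aldol condensation with the same catalyst should set C2'' as R by the same facial shielding.

Step 5
Reactants: 8 (R)-5,7-bis(benzyloxy)-2-(4-methoxyphenyl)-2H-chromene-3-carbaldehyde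
Product: 10 (R)-5,7-bis(benzyloxy)-2-(4-methoxyphenyl)-2H-chromene-3-carboxylic acid
Conditions: NaClO2, NaH2PO4, 2-methyl-2-butene, t-BuOH/THF/H2O, 0 °C to rt
Reagents that add atoms: sodium chlorite, [Na+].[O-]Cl=O
Why: Pinnick oxidation should convert the enal into the acid without touching C3=C4 or C2, the hypochlorous acid formed being trapped by 2-methyl-2-butene before it can chlorinate ring A.

Step 6
Reactants: 9 (R)-5,7-bis(benzyloxy)-2-[4-(benzyloxy)phenyl]-2H-chromene-3-carbaldehyde
Product: 11 (R)-5,7-bis(benzyloxy)-2-[4-(benzyloxy)phenyl]-2H-chromene-3-carboxylic acid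
Conditions: NaClO2, NaH2PO4, 2-methyl-2-butene, t-BuOH/THF/H2O, 0 °C to rt
Reagents that add atoms: sodium chlorite, [Na+].[O-]Cl=O
Why: Pinnick oxidation, as in step 5.

Step 7
Reactants: 10 (R)-5,7-bis(benzyloxy)-2-(4-methoxyphenyl)-2H-chromene-3-carboxylic acid
Product: 12 (R)-5,7-bis(benzyloxy)-3-bromo-2-(4-methoxyphenyl)-2H-chromene
Conditions: NBS (1.0 equiv), Et3N (10 mol %), CH2Cl2, 0 °C to rt
Reagents that add atoms: N-bromosuccinimide, O=C1CCC(=O)N1Br
Why: Catalytic Hunsdiecker-type bromodecarboxylation of a cinnamic-type acid, in which C3 (the vinylogous ortho/para position of the three ring-A oxygens) should take up electrophilic bromine and the C4 cation then lose CO2 to restore C3=C4, a single equivalent of NBS limiting attack on ring A.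

Step 8
Reactants: 11 (R)-5,7-bis(benzyloxy)-2-[4-(benzyloxy)phenyl]-2H-chromene-3-carboxylic acid
Product: 13 (R)-5,7-bis(benzyloxy)-2-[4-(benzyloxy)phenyl]-3-bromo-2H-chromene
Conditions: NBS (1.0 equiv), Et3N (10 mol %), CH2Cl2, 0 °C to rt
Reagents that add atoms: N-bromosuccinimide, O=C1CCC(=O)N1Br
Why: Hunsdiecker-type bromodecarboxylation, as in step 7.

Step 9
Reactants: 13 (R)-5,7-bis(benzyloxy)-2-[4-(benzyloxy)phenyl]-3-bromo-2H-chromene
Product: 14 (S)-2-{5,7-bis(benzyloxy)-2-[4-(benzyloxy)phenyl]-2H-chromen-3-yl}-4,4,5,5-tetramethyl-1,3,2-dioxaborolane (same spatial arrangement at C2 as 13; the descriptor changes because boron ranks below carbon)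
Conditions: B2pin2, PdCl2(PPh3)2 (3 mol %), PPh3 (6 mol %), KOPh, toluene, 50 °C
Reagents that add atoms: bis(pinacolato)diboron, CC1(C)OB(OC1(C)C)B1OC(C)(C)C(C)(C)O1
Why: Miyaura borylation of an alkenyl bromide (oxidative addition to zerovalent palladium, phenoxide-assisted boryl transfer) at a temperature that should leave the C2 stereocentre untouched.

Step 10
Reactants: 12 (R)-5,7-bis(benzyloxy)-3-bromo-2-(4-methoxyphenyl)-2H-chromene; 14 the alkenyl pinacol boronate of step 9
Product: 15 (2R,2''R)-5,7,5'',7''-tetrakis(benzyloxy)-2''-[4-(benzyloxy)phenyl]-2-(4-methoxyphenyl)-3,3''-bi(2H-chromene)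
Conditions: Pd(OAc)2 (5 mol %), SPhos (10 mol %), K3PO4, THF/H2O, 50 °C
Reagents that add atoms: none
Why: Suzuki–Miyaura coupling of an alkenyl bromide with an alkenyl boronate under a bulky biarylphosphine that tolerates the hindered 2,3-disubstituted diene, and since the heterochiral diastereomer arising from residual minor enantiomers is separable here, the enantiomeric purity of 15 should exceed that of either half.

Step 11
Reactants: 15 (2R,2''R)-penta-O-benzyl 3,3''-bi(2-aryl-2H-chromene)
Product: 17 (2S,3R,4R,2''S,3''R,4''R)-penta-O-benzyl-3,3''-biflavan-4,4''-diol (2,3-cis-3,4-trans on both rings), via C4,C4''-bis(dihydroboryl) adduct 16 (not isolated)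
Conditions: BH3·THF (6 equiv), THF, 0 °C to rt; then H2O, NaBO3·4H2O, rt
Reagents that add atoms: borane–tetrahydrofuran complex, [BH3-][O+]1CCCC1 (boron in 16, hydrogen at C3 and C3''); sodium perborate (used as tetrahydrate), [Na+].[O-]B1OO1 (oxygen at C4 and C4'')
Why: Each C3=C4 bond is a trisubstituted styrene-type terminus of the diene and should take up BH3 through the four-centre syn transition state, boron going to the less substituted benzylic C4 and hydride to the fully substituted C3; the closest precedent is hydroboration–oxidation of 3-substituted 2H-chromenes (isoflav-3-enes) and of flav-3-enes, where borane adds anti to a 2-aryl group. No ring is closed, so no mode of closure has to be chosen. Allylic 1,2-strain with the C3 substituent (the other chromene) pushes each C2 aryl group pseudoaxial over one face of its own C3=C4 bond, so the resident C2 (C2'') centre sets C3 (C3'') with hydrogen anti to the aryl group, which leaves the C3–C3'' bond cis to it, and syn addition fixes C4 (C4'') relative to C3 (C3''). Perborate then replaces boron by oxygen with retention, and the two carbinol centres are erased in step 12. The step needs regioselectivity (boron at C4, secured because C3 is the fully substituted, internal diene carbon) and face selectivity on both rings (secured by the pseudoaxial aryl groups of two halves of the same configuration). Excess borane is used so that each alkene should meet its own BH3 before the first C4–B–H unit can reach across to the other ring.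

Step 12
Reactants: 17 (2S,3R,4R,2''S,3''R,4''R)-penta-O-benzyl-3,3''-biflavan-4,4''-diol
Product: 18 (2S,3S,2''S,3''S)-5,7,5'',7''-tetrakis(benzyloxy)-2''-[4-(benzyloxy)phenyl]-2-(4-methoxyphenyl)-3,3''-biflavanone
Conditions: Dess–Martin periodinane, NaHCO3, CH2Cl2, 0 °C to rt
Reagents that add atoms: none
Why: Dess–Martin oxidation of the two secondary benzylic carbinols under buffered, non-basic conditions should give the ketones without enolisation, so the cis C2/C3 and C2''/C3'' relationships are kept (the C3 descriptors change from R to S only because C4 now outranks C2).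

Step 13
Reactants: 18 (2S,3S,2''S,3''S)-penta-O-benzyl biflavanone
Product: 19 sikokianin A, (2S,3S,2''S,3''S)-5,7,5'',7''-tetrahydroxy-2''-(4-hydroxyphenyl)-2-(4-methoxyphenyl)-3,3''-biflavanone
Conditions: H2 (1 atm), 10% Pd/C, EtOAc/MeOH, rt
Reagents that add atoms: none
Why: Catalytic hydrogenolysis should cleave the five benzyl ethers under neutral conditions that spare the aryl methyl ether, the flavanone carbonyls and the base-sensitive cis C2/C3 centres.

**Compound list**

1 | 2,4,6-trihydroxybenzaldehyde | O=Cc1c(O)cc(O)cc1O | starting material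
2 | benzyl bromide | BrCc1ccccc1 | starting material
3 | 2,4-bis(benzyloxy)-6-hydroxybenzaldehyde | O=Cc1c(O)cc(OCc2ccccc2)cc1OCc1ccccc1 | intermediate
4 | 4-(benzyloxy)benzaldehyde | O=Cc1ccc(OCc2ccccc2)cc1 | starting material
5 | (triphenylphosphoranylidene)acetaldehyde | O=CC=P(c1ccccc1)(c1ccccc1)c1ccccc1 | starting material
6 | (E)-3-[4-(benzyloxy)phenyl]prop-2-enal | O=C/C=C/c1ccc(OCc2ccccc2)cc1 | intermediate
7 | (E)-4-methoxycinnamaldehyde | COc1ccc(/C=C/C=O)cc1 | starting material
8 | (R)-5,7-bis(benzyloxy)-2-(4-methoxyphenyl)-2H-chromene-3-carbaldehyde | COc1ccc([C@H]2Oc3cc(OCc4ccccc4)cc(OCc4ccccc4)c3C=C2C=O)cc1 | intermediate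
9 | (R)-5,7-bis(benzyloxy)-2-[4-(benzyloxy)phenyl]-2H-chromene-3-carbaldehyde | O=CC1=Cc2c(OCc3ccccc3)cc(OCc3ccccc3)cc2O[C@@H]1c1ccc(OCc2ccccc2)cc1 | intermediate
10 | (R)-5,7-bis(benzyloxy)-2-(4-methoxyphenyl)-2H-chromene-3-carboxylic acid | COc1ccc([C@H]2Oc3cc(OCc4ccccc4)cc(OCc4ccccc4)c3C=C2C(=O)O)cc1 | intermediate
11 | (R)-5,7-bis(benzyloxy)-2-[4-(benzyloxy)phenyl]-2H-chromene-3-carboxylic acid | OC(=O)C1=Cc2c(OCc3ccccc3)cc(OCc3ccccc3)cc2O[C@@H]1c1ccc(OCc2ccccc2)cc1 | intermediate
12 | (R)-5,7-bis(benzyloxy)-3-bromo-2-(4-methoxyphenyl)-2H-chromene | COc1ccc([C@H]2Oc3cc(OCc4ccccc4)cc(OCc4ccccc4)c3C=C2Br)cc1 | intermediate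
13 | (R)-5,7-bis(benzyloxy)-2-[4-(benzyloxy)phenyl]-3-bromo-2H-chromene | BrC1=Cc2c(OCc3ccccc3)cc(OCc3ccccc3)cc2O[C@@H]1c1ccc(OCc2ccccc2)cc1 | intermediate
14 | (S)-2-{5,7-bis(benzyloxy)-2-[4-(benzyloxy)phenyl]-2H-chromen-3-yl}-4,4,5,5-tetramethyl-1,3,2-dioxaborolane | CC1(C)OB(OC1(C)C)C1=Cc2c(OCc3ccccc3)cc(OCc3ccccc3)cc2O[C@@H]1c1ccc(OCc2ccccc2)cc1 | intermediate
15 | (2R,2''R)-5,7,5'',7''-tetrakis(benzyloxy)-2''-[4-(benzyloxy)phenyl]-2-(4-methoxyphenyl)-3,3''-bi(2H-chromene) | COc1ccc([C@H]2Oc3cc(OCc4ccccc4)cc(OCc4ccccc4)c3C=C2C2=Cc3c(OCc4ccccc4)cc(OCc4ccccc4)cc3O[C@@H]2c2ccc(OCc3ccccc3)cc2)cc1 | intermediate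
16 | C4,C4''-bis(dihydroboryl) adduct of 15, configured as 17 with BH2 in place of each hydroxyl | COc1ccc([C@H]2Oc3cc(OCc4ccccc4)cc(OCc4ccccc4)c3[C@H](B)[C@H]2[C@@H]2[C@@H](B)c3c(OCc4ccccc4)cc(OCc4ccccc4)cc3O[C@@H]2c2ccc(OCc3ccccc3)cc2)cc1 | intermediate
17 | (2S,3R,4R,2''S,3''R,4''R)-5,7,5'',7''-tetrakis(benzyloxy)-2''-[4-(benzyloxy)phenyl]-2-(4-methoxyphenyl)-3,3''-biflavan-4,4''-diol | COc1ccc([C@H]2Oc3cc(OCc4ccccc4)cc(OCc4ccccc4)c3[C@H](O)[C@H]2[C@@H]2[C@@H](O)c3c(OCc4ccccc4)cc(OCc4ccccc4)cc3O[C@@H]2c2ccc(OCc3ccccc3)cc2)cc1 | intermediate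
18 | (2S,3S,2''S,3''S)-5,7,5'',7''-tetrakis(benzyloxy)-2''-[4-(benzyloxy)phenyl]-2-(4-methoxyphenyl)-3,3''-biflavanone | COc1ccc([C@H]2Oc3cc(OCc4ccccc4)cc(OCc4ccccc4)c3C(=O)[C@H]2[C@@H]2C(=O)c3c(OCc4ccccc4)cc(OCc4ccccc4)cc3O[C@@H]2c2ccc(OCc3ccccc3)cc2)cc1 | intermediate
19 | sikokianin A | COc1ccc([C@H]2Oc3cc(O)cc(O)c3C(=O)[C@H]2[C@@H]2C(=O)c3c(O)cc(O)cc3O[C@@H]2c2ccc(O)cc2)cc1 | target

**Step count**

Total: 13 steps. Longest linear sequence: 9 steps (steps 1, 4, 6, 8, 9, 10, 11, 12, 13).

**Steps most likely to fail**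

Step 11. Borane may add syn to the aryl group on one ring, or the first C4–BH2 unit may deliver hydride across to the second alkene so that the C3''/C4'' face is no longer set by C2''; either process would leave C3/C3'' epimers in 17. The fallback sets out from 17 and comes back at 18, and moves the control of C3 from borane addition to kinetic protonation. The epimer mixture is oxidised as in step 12, giving 18 together with its 2,3-trans isomers, the extreme case being the doubly epimerised (2S,3R,2''S,3''R)-penta-O-benzyl biflavanone F1. Soft enolisation (TMSOTf, Et3N, CH2Cl2, 0 °C) should converge all C3 epimers on (2R,2''R)-penta-O-benzyl-4,4''-bis(trimethylsilyloxy)-3,3''-bi(2H-chromene) F2. Fluoride-triggered protonation at −78 °C (n-Bu4NF premixed with acetic acid, THF) should then deliver the proton to C3 and C3'' from the face away from each pseudoaxial C2 aryl group and return 18.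

Step 7 (step 8 is the same reaction on the other half and shares the risk). Electrophilic bromine may attack C6 or C8 of the trioxygenated ring A in competition with C3, or the C4 cation may be captured before CO2 is lost. The fallback sets out from aldehydes 8 and 9 and comes back at 15 and 14; it removes the formyl carbon by oxygen insertion, so no electrophilic halogen is needed. Baeyer–Villiger oxidation of 8 (H2O2, catalytic 2-nitrobenzeneseleninic acid, CH2Cl2) should give (R)-5,7-bis(benzyloxy)-2-(4-methoxyphenyl)-2H-chromen-3-yl formate F3 by vinyl migration. Cleavage with MeLi (2 equiv, THF, −78 °C) should give the C3=C4 lithium enolate, which is trapped with N-phenylbis(trifluoromethanesulfonimide) as (R)-5,7-bis(benzyloxy)-2-(4-methoxyphenyl)-2H-chromen-3-yl trifluoromethanesulfonate F4. F4 takes the place of 12 in step 10 and gives 15. The same two operations on 9 would give (R)-5,7-bis(benzyloxy)-2-[4-(benzyloxy)phenyl]-2H-chromen-3-yl formate F5 and the corresponding trifluoromethanesulfonate F6, which would be borylated under the conditions of step 9 to 14.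

Step 10. Protodeboronation of 14 and slow transmetalation between two hindered alkenyl partners may divert the coupling to reduced or homocoupled chromenes. The fallback sets out from 13 and comes back at 15, and replaces the base-dependent boron transmetalation by a neutral tin-to-copper-to-palladium transfer. Stannylation of 13 (Me3SnSnMe3, Pd(PPh3)4, toluene, 80 °C) should give (R)-5,7-bis(benzyloxy)-2-[4-(benzyloxy)phenyl]-3-(trimethylstannyl)-2H-chromene F7. Stille coupling of F7 with 12 (Pd(PPh3)4, CuI, CsF, DMF, 45 °C) should give 15.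

**Further compounds**

F1 | step 11 | (2S,3R,2''S,3''R)-5,7,5'',7''-tetrakis(benzyloxy)-2''-[4-(benzyloxy)phenyl]-2-(4-methoxyphenyl)-3,3''-biflavanone | COc1ccc([C@H]2Oc3cc(OCc4ccccc4)cc(OCc4ccccc4)c3C(=O)[C@@H]2[C@H]2C(=O)c3c(OCc4ccccc4)cc(OCc4ccccc4)cc3O[C@@H]2c2ccc(OCc3ccccc3)cc2)cc1
F2 | step 11 | (2R,2''R)-5,7,5'',7''-tetrakis(benzyloxy)-2''-[4-(benzyloxy)phenyl]-2-(4-methoxyphenyl)-4,4''-bis(trimethylsilyloxy)-3,3''-bi(2H-chromene) | COc1ccc([C@H]2Oc3cc(OCc4ccccc4)cc(OCc4ccccc4)c3C(O[Si](C)(C)C)=C2C2=C(O[Si](C)(C)C)c3c(OCc4ccccc4)cc(OCc4ccccc4)cc3O[C@@H]2c2ccc(OCc3ccccc3)cc2)cc1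
F3 | step 7 | (R)-5,7-bis(benzyloxy)-2-(4-methoxyphenyl)-2H-chromen-3-yl formate | COc1ccc([C@H]2Oc3cc(OCc4ccccc4)cc(OCc4ccccc4)c3C=C2OC=O)cc1
F4 | step 7 | (R)-5,7-bis(benzyloxy)-2-(4-methoxyphenyl)-2H-chromen-3-yl trifluoromethanesulfonate | COc1ccc([C@H]2Oc3cc(OCc4ccccc4)cc(OCc4ccccc4)c3C=C2OS(=O)(=O)C(F)(F)F)cc1
F5 | step 7 | (R)-5,7-bis(benzyloxy)-2-[4-(benzyloxy)phenyl]-2H-chromen-3-yl formate | O=COC1=Cc2c(OCc3ccccc3)cc(OCc3ccccc3)cc2O[C@@H]1c1ccc(OCc2ccccc2)cc1
F6 | step 7 | (R)-5,7-bis(benzyloxy)-2-[4-(benzyloxy)phenyl]-2H-chromen-3-yl trifluoromethanesulfonate | FC(F)(F)S(=O)(=O)OC1=Cc2c(OCc3ccccc3)cc(OCc3ccccc3)cc2O[C@@H]1c1ccc(OCc2ccccc2)cc1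
F7 | step 10 | (R)-5,7-bis(benzyloxy)-2-[4-(benzyloxy)phenyl]-3-(trimethylstannyl)-2H-chromene | C[Sn](C)(C)C1=Cc2c(OCc3ccccc3)cc(OCc3ccccc3)cc2O[C@@H]1c1ccc(OCc2ccccc2)cc1
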